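**Plan**

1. Numbering (that of the target): C1 lactone carbonyl; ring C = N, C5, C4, C3, C2, C22 (NCH2); ring B = N, C5–C9; ring A = C9–C13; side chain C14(Me)–C21.
2. Retrosynthesis cuts, in order: the lactone C1–O bond, C16–C17 (alkynylation), C15≡C16 (homologation of a C15 carbonyl), ring C at C2=C3 and N–C22, then ring B at C6–C7 and C8–C9 together. Ring B holds the unit C6–C5–N–C9, which is a 2-aza-1,3-diene (C6=C5–N=C9) once C9 is the carbonyl carbon of a ring A ketone, and C7–C8 is two bare methylenes, an ethylene equivalent.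
3. Forward: ring A ketone 5 from the pool lactone 1; a three-component aza-Wittig/[4+2] sequence builds ring B and the spiro carbon; imine reduction; ring C by N-alkylation and ring-closing metathesis; C15 amide to alkyne; union with chloro-enal 23; Z-alkene; 15-membered lactone.
4. Stereochemistry: C13 from 1; C14 by convex-face methylation; C9 by cycloaddition anti to the C13 arm; C5 by hydride addition to the cyclic imine; C17 by ligand-controlled alkynylation; 15Z by semi-hydrogenation; chloroalkene geometry from the six-membered lactone 20.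

Key step: step 6

Remark: the target is read exactly as drawn (15Z; Cl trans to C17 across C18=C19; 5R,9S,13R,14S,17R), and 6 and 19 are treated as catalogue compounds; locants C1–C22 in the text are those of the target, systematic names carry their own.

**Route**

Step 1
Reactants: 1 (1R,5S)-2-oxabicyclo[3.3.0]oct-6-en-3-one
Product: 2 (3aR,6aR)-hexahydro-2H-cyclopenta[b]furan-2-one
Conditions: H2 (1 atm), 10% Pd/C, EtOAc, rt
Reagents that add atoms: none
Why: Heterogeneous hydrogenation of the isolated ring alkene, which would otherwise end as a β,γ-enone, leaves both ring-fusion centers untouched.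

Step 2
Reactants: 2 (3aR,6aR)-hexahydro-2H-cyclopenta[b]furan-2-one
Product: 3 (3R,3aR,6aR)-3-methylhexahydro-2H-cyclopenta[b]furan-2-one
Conditions: LiN(iPr)2, THF, −78 °C; MeI, −78 → −40 °C
Reagents that add atoms: iodomethane, CI
Why: Enolate alkylation of a cis-fused bicyclic γ-lactone should take MeI on the convex face, trans to the cyclopentane ring, which sets C14.

Step 3
Reactants: 3 (3R,3aR,6aR)-3-methylhexahydro-2H-cyclopenta[b]furan-2-one
Product: 4 (2R)-2-[(1R,2R)-2-hydroxycyclopentyl]-N,N-dimethylpropanamide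
Conditions: Me2NH (2 M in THF), AlMe3, CH2Cl2, 0 °C → rt
Reagents that add atoms: dimethylamine, CNC
Why: Aluminium amide aminolysis of the lactone (Weinreb-type amidation) opens the ring without enolizing C14 and frees the C9 hydroxyl.

Step 4
Reactants: 4 (2R)-2-[(1R,2R)-2-hydroxycyclopentyl]-N,N-dimethylpropanamide
Product: 5 (2R)-N,N-dimethyl-2-[(1R)-2-oxocyclopentyl]propanamide
Conditions: Dess–Martin periodinane, CH2Cl2, 0 °C → rt
Reagents that add atoms: none
Why: Dess–Martin oxidation of the secondary alcohol under non-basic conditions should give the ring A ketone without epimerizing C13, now α to the carbonyl.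

Step 5
Reactants: 6 pent-1-en-4-yne
Product: 7 2-azidopenta-1,4-diene
Conditions: TMSN3, Ag2CO3 (10 mol %), H2O (2 equiv), DMSO, 80 °C; extracted and kept as a dilute toluene solution
Reagents that add atoms: azidotrimethylsilane, C[Si](C)(C)N=[N+]=[N-]
Why: Silver-catalysed Markovnikov hydroazidation of the terminal alkyne should give the 1-substituted vinyl azide and leave the allyl group alone.

Step 6
Reactants: 5 (2R)-N,N-dimethyl-2-[(1R)-2-oxocyclopentyl]propanamide, 7 2-azidopenta-1,4-diene, 8 phenyl vinyl sulfone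
Product: 11 (2R)-N,N-dimethyl-2-[(1R,5R)-10-(phenylsulfonyl)-7-(prop-2-en-1-yl)-6-azaspiro[4.5]dec-6-en-1-yl]propanamide (both epimers at the sulfonyl carbon), via N-vinylic phosphazene 9 (not isolated), via 2-aza-1,3-diene 10 (not isolated)
Conditions: 7, PMe3 (1.0 equiv), toluene, 0 °C → rt; then 5, 80 °C; then 8 (3 equiv), BHT (cat.), 100 °C, sealed tube
Reagents that add atoms: none
Why: Proposed new method: Staudinger reaction of 7 with PMe3 gives phosphazene 9, aza-Wittig reaction of 9 with ketone 5 gives under neutral conditions the 2-aza-1,3-diene 10 (C6=C5–N=C9), and 10 should add phenyl vinyl sulfone in a normal-electron-demand, strongly asynchronous [4+2] cycloaddition (in the limit, Michael addition of C6 to the sulfone β-carbon followed by Mannich-type closure of the α-sulfonyl carbanion on C9 of the 2-azaallenium ion), so that C6–C7 and C8–C9 form in one operation. The closest known reaction types are the tandem aza-Wittig/aza-Diels–Alder reaction of N-vinylic phosphazenes with aldehydes and the Diels–Alder reaction of 2-aza-1,3-dienes with electron-poor alkenes; new here is a diene made from an enolizable, α-stereogenic cyclopentanone whose imine carbon becomes a spiro aza-quaternary center. Ring B closes in a suprafacial 4π + 2π mode (a 6-endo-trig closure onto C=N in the stepwise limit). C9 is set by approach of the dienophile to the face of the cyclopentylidene imine anti to the C14 arm on the neighbouring carbon C13, which places N cis and C8 trans to that arm, while the sulfonyl-bearing C8 forms without control and is erased in step 8. The step needs regioselectivity, reaction through tautomer 10 and retention of C13: polarity matching joins the unsubstituted nucleophilic terminus C6 to the sulfone β-carbon and leaves the sulfonyl group on C8, the terminal CH2 of 10 is its only unhindered nucleophilic site, and the acid- and base-free aza-Wittig conditions are meant to keep imine–enamine exchange at C13 slow.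

Step 7
Reactants: 11 (2R)-N,N-dimethyl-2-[(1R,5R)-10-(phenylsulfonyl)-7-(prop-2-en-1-yl)-6-azaspiro[4.5]dec-6-en-1-yl]propanamide
Product: 12 (2R)-N,N-dimethyl-2-[(1R,5R,7R)-10-(phenylsulfonyl)-7-(prop-2-en-1-yl)-6-azaspiro[4.5]decan-1-yl]propanamide
Conditions: NaBH4, MeOH, −20 → 0 °C
Reagents that add atoms: none
Why: Hydride reduction of the cyclic ketimine by axial attack on the half-chair with the bulkier C13 branch pseudoequatorial should deliver H to the face of the ring A methylene C10 and leave the C5 allyl group equatorial and cis to C13, the 2,6-cis outcome usual for Δ1-piperideines.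

Step 8
Reactants: 12 (2R)-N,N-dimethyl-2-[(1R,5R,7R)-10-(phenylsulfonyl)-7-(prop-2-en-1-yl)-6-azaspiro[4.5]decan-1-yl]propanamide
Product: 13 (2R)-N,N-dimethyl-2-[(1R,5S,7R)-7-(prop-2-en-1-yl)-6-azaspiro[4.5]decan-1-yl]propanamide
Conditions: 6% Na(Hg), Na2HPO4, MeOH/THF, −20 °C → rt
Reagents that add atoms: none
Why: Reductive desulfonylation of the secondary alkyl phenyl sulfone, done after imine reduction so that the β-nitrogen is a poor leaving group, removes the only uncontrolled stereocenter.

Step 9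
Reactants: 13 (2R)-N,N-dimethyl-2-[(1R,5S,7R)-7-(prop-2-en-1-yl)-6-azaspiro[4.5]decan-1-yl]propanamide, 14 methyl 2-(bromomethyl)acrylate
Product: 15 methyl 2-{[(1R,5S,7R)-1-[(2R)-1-(dimethylamino)-1-oxopropan-2-yl]-7-(prop-2-en-1-yl)-6-azaspiro[4.5]decan-6-yl]methyl}prop-2-enoate
Conditions: K2CO3, MeCN, 50 °C
Reagents that add atoms: none
Why: N-Alkylation of the hindered secondary amine by the reactive allylic bromide (SN2 and SN2′ give the same product) installs C22, C2 and C1.

Step 10
Reactants: 15 methyl 2-{[(1R,5S,7R)-1-[(2R)-1-(dimethylamino)-1-oxopropan-2-yl]-7-(prop-2-en-1-yl)-6-azaspiro[4.5]decan-6-yl]methyl}prop-2-enoate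
Product: 16 methyl (1S,2R,9a'R)-2-[(2R)-1-(dimethylamino)-1-oxopropan-2-yl]-1',4',7',8',9',9a'-hexahydrospiro[cyclopentane-1,6'-quinolizine]-3'-carboxylate
Conditions: second-generation Grubbs catalyst RuCl2(=CHPh)(H2IMes)(PCy3) (5 mol %), CH2Cl2, 40 °C
Reagents that add atoms: none
Why: Ring-closing metathesis between the allyl group and the 2-substituted acrylate should close ring C as the trisubstituted enoate, the nitrogen being shielded by the spiro center.

Step 11
Reactants: 16 methyl (1S,2R,9a'R)-2-[(2R)-1-(dimethylamino)-1-oxopropan-2-yl]-1',4',7',8',9',9a'-hexahydrospiro[cyclopentane-1,6'-quinolizine]-3'-carboxylate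
Product: 17 methyl (1S,2R,9a'R)-2-[(2R)-1-oxopropan-2-yl]-1',4',7',8',9',9a'-hexahydrospiro[cyclopentane-1,6'-quinolizine]-3'-carboxylate
Conditions: Cp2Zr(H)Cl (1.5 equiv), THF, rt, 20 min; silica gel work-up
Reagents that add atoms: none
Why: Schwartz-reagent reduction of the tertiary amide to the aldehyde through a stable zirconated hemiaminal is chemoselective over the conjugated methyl ester and does not enolize C14.

Step 12
Reactants: 17 methyl (1S,2R,9a'R)-2-[(2R)-1-oxopropan-2-yl]-1',4',7',8',9',9a'-hexahydrospiro[cyclopentane-1,6'-quinolizine]-3'-carboxylate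
Product: 18 methyl (1S,2R,9a'R)-2-[(2R)-but-3-yn-2-yl]-1',4',7',8',9',9a'-hexahydrospiro[cyclopentane-1,6'-quinolizine]-3'-carboxylate
Conditions: dimethyl (1-diazo-2-oxopropyl)phosphonate, K2CO3, MeOH, 0 °C → rt
Reagents that add atoms: dimethyl (1-diazo-2-oxopropyl)phosphonate, CC(=O)C(=[N+]=[N-])P(=O)(OC)OC
Why: Ohira–Bestmann homologation turns the aldehyde into the terminal alkyne (C16 comes from the reagent) under mild base, and the methyl ester matches the methanol solvent.

Step 13
Reactants: 19 dihydro-2H-pyran-2,4(3H)-dione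
Product: 20 4-chloro-5,6-dihydro-2H-pyran-2-one
Conditions: (COCl)2, DMF (cat.), CH2Cl2, 0 °C → rt
Reagents that add atoms: oxalyl chloride, ClC(=O)C(=O)Cl
Why: Vilsmeier-type chlorination of the cyclic 1,3-dicarbonyl compound through its enol should give the β-chloro enoate, and the ring holds C17 and C20 cis across the future C18=C19 bond.

Step 14
Reactants: 20 4-chloro-5,6-dihydro-2H-pyran-2-one
Product: 21 (2E)-3-chloro-5-hydroxy-N-methoxy-N-methylpent-2-enamide
Conditions: MeNH(OMe)·HCl, AlMe3, CH2Cl2, −20 → 0 °C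
Reagents that add atoms: N,O-dimethylhydroxylamine hydrochloride, CNOC.Cl
Why: Aluminium amide opening of the lactone at the acyl carbon gives the Weinreb amide and carries the alkene geometry over from the ring.

Step 15
Reactants: 21 (2E)-3-chloro-5-hydroxy-N-methoxy-N-methylpent-2-enamide
Product: 22 (2E)-5-[(tert-butyldimethylsilyl)oxy]-3-chloro-N-methoxy-N-methylpent-2-enamide
Conditions: TBSCl, imidazole, CH2Cl2, 0 °C → rt
Reagents that add atoms: tert-butyldimethylsilyl chloride, CC(C)(C)[Si](C)(C)Cl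
Why: Silylation of the primary alcohol, done at once, keeps the hydroxy amide from closing back to the lactone.

Step 16
Reactants: 22 (2E)-5-[(tert-butyldimethylsilyl)oxy]-3-chloro-N-methoxy-N-methylpent-2-enamide
Product: 23 (2E)-5-[(tert-butyldimethylsilyl)oxy]-3-chloropent-2-enal
Conditions: iBu2AlH, THF, −78 °C; aqueous KNaC4H4O6 (potassium sodium tartrate) work-up
Reagents that add atoms: none
Why: Weinreb amide reduction stops at the aldehyde through the chelated tetrahedral intermediate, and 1,2-hydride delivery leaves the β-chloro enal geometry intact.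

Step 17
Reactants: 18 methyl (1S,2R,9a'R)-2-[(2R)-but-3-yn-2-yl]-1',4',7',8',9',9a'-hexahydrospiro[cyclopentane-1,6'-quinolizine]-3'-carboxylate, 23 (2E)-5-[(tert-butyldimethylsilyl)oxy]-3-chloropent-2-enal
Product: 24 methyl (1S,2R,9a'R)-2-[(2R,5S,6E)-9-[(tert-butyldimethylsilyl)oxy]-7-chloro-5-hydroxynon-6-en-3-yn-2-yl]-1',4',7',8',9',9a'-hexahydrospiro[cyclopentane-1,6'-quinolizine]-3'-carboxylate
Conditions: Me2Zn (3 equiv), (R,R)-ProPhenol ligand (20 mol %), Ph3P=O (40 mol %), toluene, 4 °C; 23 in excess (1.5 equiv)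
Reagents that add atoms: none
Why: Asymmetric alkynylation of an α,β-unsaturated aldehyde with Me2Zn and the ProPhenol ligand should deliver the alkynyl group to the Re face of the enal and so set C17 (S here by the sequence rule, R after step 18, same geometry) independently of the remote core stereocenters, while ester, amine and vinyl chloride tolerate the organozinc.

Step 18
Reactants: 24 methyl (1S,2R,9a'R)-2-[(2R,5S,6E)-9-[(tert-butyldimethylsilyl)oxy]-7-chloro-5-hydroxynon-6-en-3-yn-2-yl]-1',4',7',8',9',9a'-hexahydrospiro[cyclopentane-1,6'-quinolizine]-3'-carboxylate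
Product: 25 methyl (1S,2R,9a'R)-2-[(2S,3Z,5R,6E)-9-[(tert-butyldimethylsilyl)oxy]-7-chloro-5-hydroxynona-3,6-dien-2-yl]-1',4',7',8',9',9a'-hexahydrospiro[cyclopentane-1,6'-quinolizine]-3'-carboxylate
Conditions: H2 (1 atm), Pd/CaCO3 poisoned with Pb(OAc)2 (Lindlar catalyst), quinoline, EtOAc, rt
Reagents that add atoms: none
Why: Lindlar semi-hydrogenation adds H2 syn to the alkyne and should give the 15Z alkene without reducing the vinyl chloride or the trisubstituted enoate.

Step 19
Reactants: 25 methyl (1S,2R,9a'R)-2-[(2S,3Z,5R,6E)-9-[(tert-butyldimethylsilyl)oxy]-7-chloro-5-hydroxynona-3,6-dien-2-yl]-1',4',7',8',9',9a'-hexahydrospiro[cyclopentane-1,6'-quinolizine]-3'-carboxylate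
Product: 26 methyl (1S,2R,9a'R)-2-[(2S,3Z,5R,6E)-7-chloro-5,9-dihydroxynona-3,6-dien-2-yl]-1',4',7',8',9',9a'-hexahydrospiro[cyclopentane-1,6'-quinolizine]-3'-carboxylate
Conditions: HF·pyridine, pyridine, THF, 0 °C → rt
Reagents that add atoms: none
Why: Buffered fluoride cleavage of the primary silyl ether, with excess pyridine, keeps the medium from ionizing the doubly allylic C17 alcohol.

Step 20
Reactants: 26 methyl (1S,2R,9a'R)-2-[(2S,3Z,5R,6E)-7-chloro-5,9-dihydroxynona-3,6-dien-2-yl]-1',4',7',8',9',9a'-hexahydrospiro[cyclopentane-1,6'-quinolizine]-3'-carboxylate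
Product: 27 (1S,2R,9a'R)-2-[(2S,3Z,5R,6E)-7-chloro-5,9-dihydroxynona-3,6-dien-2-yl]-1',4',7',8',9',9a'-hexahydrospiro[cyclopentane-1,6'-quinolizine]-3'-carboxylic acid
Conditions: LiOH·H2O, THF/MeOH/H2O, rt; AcOH to pH 6
Reagents that add atoms: lithium hydroxide monohydrate, [Li+].[OH-].O
Why: Saponification of the methyl enoate should give the seco acid, the vinyl chloride and the allylic alcohol being stable to aqueous hydroxide at rt.

Step 21
Reactants: 27 (1S,2R,9a'R)-2-[(2S,3Z,5R,6E)-7-chloro-5,9-dihydroxynona-3,6-dien-2-yl]-1',4',7',8',9',9a'-hexahydrospiro[cyclopentane-1,6'-quinolizine]-3'-carboxylic acid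
Product: 28 target macrolactone (5R,9S,13R,14S,17R; 15Z; 18E)
Conditions: 2-methyl-6-nitrobenzoic anhydride (MNBA), DMAP, CH2Cl2 (1 mM, slow addition), rt
Reagents that add atoms: none
Why: Shiina macrolactonization through the mixed anhydride should close the 15-membered ring at the primary C21 hydroxyl, which reacts much faster than the secondary C17 hydroxyl could close a strained 11-membered ring holding the Z-alkene.

**Compound list**

1 | (1R,5S)-2-oxabicyclo[3.3.0]oct-6-en-3-one | C1C(=O)O[C@@H]2CC=C[C@H]12 | starting material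
2 | (3aR,6aR)-hexahydro-2H-cyclopenta[b]furan-2-one | C1C(=O)O[C@@H]2CCC[C@H]12 | intermediate
3 | (3R,3aR,6aR)-3-methylhexahydro-2H-cyclopenta[b]furan-2-one | C[C@H]1C(=O)O[C@@H]2CCC[C@H]12 | intermediate
4 | (2R)-2-[(1R,2R)-2-hydroxycyclopentyl]-N,N-dimethylpropanamide | C[C@@H](C(=O)N(C)C)[C@H]1CCC[C@H]1O | intermediate
5 | (2R)-N,N-dimethyl-2-[(1R)-2-oxocyclopentyl]propanamide | C[C@@H](C(=O)N(C)C)[C@H]1CCCC1=O | intermediate
6 | pent-1-en-4-yne | C=CCC#C | starting material
7 | 2-azidopenta-1,4-diene | C=C(CC=C)N=[N+]=[N-] | intermediate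
8 | phenyl vinyl sulfone | C=CS(=O)(=O)c1ccccc1 | starting material
9 | N-(penta-1,4-dien-2-yl)-P,P,P-trimethylphosphine imide (N-vinylic phosphazene) | C=C(CC=C)N=P(C)(C)C | intermediate (not isolated)
10 | (2R)-N,N-dimethyl-2-[(1R)-2-(penta-1,4-dien-2-ylimino)cyclopentyl]propanamide (2-aza-1,3-diene; C=N geometry not fixed) | C[C@@H](C(=O)N(C)C)[C@H]1CCCC1=NC(=C)CC=C | intermediate (not isolated)
11 | (2R)-N,N-dimethyl-2-[(1R,5R)-10-(phenylsulfonyl)-7-(prop-2-en-1-yl)-6-azaspiro[4.5]dec-6-en-1-yl]propanamide (both epimers at C-10) | C[C@@H](C(=O)N(C)C)[C@H]1CCC[C@@]12N=C(CC=C)CCC2S(=O)(=O)c3ccccc3 | intermediate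
12 | (2R)-N,N-dimethyl-2-[(1R,5R,7R)-10-(phenylsulfonyl)-7-(prop-2-en-1-yl)-6-azaspiro[4.5]decan-1-yl]propanamide (both epimers at C-10) | C[C@@H](C(=O)N(C)C)[C@H]1CCC[C@@]12N[C@@H](CC=C)CCC2S(=O)(=O)c3ccccc3 | intermediate
13 | (2R)-N,N-dimethyl-2-[(1R,5S,7R)-7-(prop-2-en-1-yl)-6-azaspiro[4.5]decan-1-yl]propanamide | C[C@@H](C(=O)N(C)C)[C@H]1CCC[C@@]12N[C@@H](CC=C)CCC2 | intermediate
14 | methyl 2-(bromomethyl)acrylate | C=C(CBr)C(=O)OC | starting material
15 | methyl 2-{[(1R,5S,7R)-1-[(2R)-1-(dimethylamino)-1-oxopropan-2-yl]-7-(prop-2-en-1-yl)-6-azaspiro[4.5]decan-6-yl]methyl}prop-2-enoate | C[C@@H](C(=O)N(C)C)[C@H]1CCC[C@@]12N(CC(=C)C(=O)OC)[C@@H](CC=C)CCC2 | intermediate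
16 | methyl (1S,2R,9a'R)-2-[(2R)-1-(dimethylamino)-1-oxopropan-2-yl]-1',4',7',8',9',9a'-hexahydrospiro[cyclopentane-1,6'-quinolizine]-3'-carboxylate | C[C@@H](C(=O)N(C)C)[C@H]1CCC[C@@]12N3CC(C(=O)OC)=CC[C@H]3CCC2 | intermediate
17 | methyl (1S,2R,9a'R)-2-[(2R)-1-oxopropan-2-yl]-1',4',7',8',9',9a'-hexahydrospiro[cyclopentane-1,6'-quinolizine]-3'-carboxylate | C[C@@H](C=O)[C@H]1CCC[C@@]12N3CC(C(=O)OC)=CC[C@H]3CCC2 | intermediate
18 | methyl (1S,2R,9a'R)-2-[(2R)-but-3-yn-2-yl]-1',4',7',8',9',9a'-hexahydrospiro[cyclopentane-1,6'-quinolizine]-3'-carboxylate | C[C@@H](C#C)[C@H]1CCC[C@@]12N3CC(C(=O)OC)=CC[C@H]3CCC2 | intermediate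
19 | dihydro-2H-pyran-2,4(3H)-dione | O=C1CC(=O)CCO1 | starting material
20 | 4-chloro-5,6-dihydro-2H-pyran-2-one | O=C1C=C(Cl)CCO1 | intermediate
21 | (2E)-3-chloro-5-hydroxy-N-methoxy-N-methylpent-2-enamide | CON(C)C(=O)/C=C(/Cl)CCO | intermediate
22 | (2E)-5-[(tert-butyldimethylsilyl)oxy]-3-chloro-N-methoxy-N-methylpent-2-enamide | CON(C)C(=O)/C=C(/Cl)CCO[Si](C)(C)C(C)(C)C | intermediate
23 | (2E)-5-[(tert-butyldimethylsilyl)oxy]-3-chloropent-2-enal | O=C/C=C(/Cl)CCO[Si](C)(C)C(C)(C)C | intermediate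
24 | methyl (1S,2R,9a'R)-2-[(2R,5S,6E)-9-[(tert-butyldimethylsilyl)oxy]-7-chloro-5-hydroxynon-6-en-3-yn-2-yl]-1',4',7',8',9',9a'-hexahydrospiro[cyclopentane-1,6'-quinolizine]-3'-carboxylate | C[C@@H](C#C[C@@H](O)/C=C(/Cl)CCO[Si](C)(C)C(C)(C)C)[C@H]1CCC[C@@]12N3CC(C(=O)OC)=CC[C@H]3CCC2 | intermediate
25 | methyl (1S,2R,9a'R)-2-[(2S,3Z,5R,6E)-9-[(tert-butyldimethylsilyl)oxy]-7-chloro-5-hydroxynona-3,6-dien-2-yl]-1',4',7',8',9',9a'-hexahydrospiro[cyclopentane-1,6'-quinolizine]-3'-carboxylate | C[C@@H](/C=C\[C@@H](O)/C=C(/Cl)CCO[Si](C)(C)C(C)(C)C)[C@H]1CCC[C@@]12N3CC(C(=O)OC)=CC[C@H]3CCC2 | intermediate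
26 | methyl (1S,2R,9a'R)-2-[(2S,3Z,5R,6E)-7-chloro-5,9-dihydroxynona-3,6-dien-2-yl]-1',4',7',8',9',9a'-hexahydrospiro[cyclopentane-1,6'-quinolizine]-3'-carboxylate | C[C@@H](/C=C\[C@@H](O)/C=C(/Cl)CCO)[C@H]1CCC[C@@]12N3CC(C(=O)OC)=CC[C@H]3CCC2 | intermediate
27 | (1S,2R,9a'R)-2-[(2S,3Z,5R,6E)-7-chloro-5,9-dihydroxynona-3,6-dien-2-yl]-1',4',7',8',9',9a'-hexahydrospiro[cyclopentane-1,6'-quinolizine]-3'-carboxylic acid | C[C@@H](/C=C\[C@@H](O)/C=C(/Cl)CCO)[C@H]1CCC[C@@]12N3CC(C(=O)O)=CC[C@H]3CCC2 | intermediate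
28 | target macrolactone CNP0129639.4 (5R,9S,13R,14S,17R; 15Z; 18E) | C[C@H]1/C=C\[C@@H](O)/C=C(/Cl)CCOC(=O)C2=CC[C@H]3CCC[C@]4(CCC[C@H]14)N3C2 | target

**Step count and risks**

Total step count: 21. Longest linear sequence: 16 steps (steps 1–4, 6–12, 17–21, from 1 to 28).

Steps most likely to fail:

1. Step 6 (Proposed new method). The aza-Wittig condensation may be slow on the α-branched ketone. The azadiene may tautomerize, which would scramble C13 or lead to reaction through a ring A enamine carbon. The cycloaddition may end by proton transfer instead of ring closure, so that no spirocycle forms. Fallback with known chemistry, from 5, returning at 13: condensation of 5 with (R)-tert-butanesulfinamide (Ti(OEt)4, THF, 60 °C) should give the N-sulfinyl ketimine F1. Pent-4-enylmagnesium bromide (CH2Cl2, −78 °C) should add to C9 anti to the C13 arm to give the sulfinamide F2. Cross-metathesis with acrolein (second-generation Grubbs catalyst) should give the enal F3. HCl in wet dioxane removes the sulfinyl group, and on neutralization the free amine should close ring B by intramolecular aza-Michael addition under thermodynamic control to the amino aldehyde F4. Methylenation with Ph3P=CH2 returns to 13.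

2. Step 17. Turnover or facial selectivity may be poor because the basic tertiary amine of 18 binds the zinc catalyst and the limiting alkyne is hindered. The enal 23 may also isomerize about C18=C19 before it reacts. Fallback, from 18 and 22, returning at 24: deprotonation of 18 with LiN(SiMe3)2 (THF, −78 °C) and acylation of the lithium acetylide by Weinreb amide 22 should give the ynone F5. Midland reduction with (S)-Alpine-Borane (B-isopinocampheyl-9-borabicyclo[3.3.1]nonane from (−)-α-pinene), in which the alkynyl group acts as the small substituent, should return to 24.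

3. Step 21. The unprotected C17 hydroxyl may be acylated, or intermolecular esterification may outrun ring closure. Fallback, from 25, returning at 28: silylation (TBSOTf, 2,6-lutidine) should give the bis-silyl ether F6. HF·pyridine/pyridine should cleave only the primary silyl ether to give the alcohol F7. LiOH should give the C17-silylated seco acid F8. Carbodiimide macrolactonization (DCC, DMAP, DMAP·HCl, CHCl3, reflux, high dilution) should give the silyl-protected macrolactone F9, and HF·pyridine then frees 28.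

Further compounds
F1 | step 6 | (2R)-N,N-dimethyl-2-[(1R)-2-{[(R)-tert-butylsulfinyl]imino}cyclopentyl]propanamide | C[C@@H](C(=O)N(C)C)[C@H]1CCCC1=N[S@](=O)C(C)(C)C
F2 | step 6 | (2R)-N,N-dimethyl-2-[(1R)-2-{[(R)-tert-butylsulfinyl]amino}-2-(pent-4-en-1-yl)cyclopentyl]propanamide, pentenyl group trans to the propanamide arm | C[C@@H](C(=O)N(C)C)[C@H]1CCC[C@@]1(CCCC=C)N[S@](=O)C(C)(C)C
F3 | step 6 | (2R)-N,N-dimethyl-2-[(1R)-2-{[(R)-tert-butylsulfinyl]amino}-2-[(4E)-6-oxohex-4-en-1-yl]cyclopentyl]propanamide, same ring configuration as F2 | C[C@@H](C(=O)N(C)C)[C@H]1CCC[C@@]1(CCC/C=C/C=O)N[S@](=O)C(C)(C)C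
F4 | step 6 | (2R)-N,N-dimethyl-2-[(1R,5S,7R)-7-(2-oxoethyl)-6-azaspiro[4.5]decan-1-yl]propanamide | C[C@@H](C(=O)N(C)C)[C@H]1CCC[C@@]12N[C@@H](CC=O)CCC2
F5 | step 17 | methyl (1S,2R,9a'R)-2-[(2R,6E)-9-[(tert-butyldimethylsilyl)oxy]-7-chloro-5-oxonon-6-en-3-yn-2-yl]-1',4',7',8',9',9a'-hexahydrospiro[cyclopentane-1,6'-quinolizine]-3'-carboxylate | C[C@@H](C#CC(=O)/C=C(/Cl)CCO[Si](C)(C)C(C)(C)C)[C@H]1CCC[C@@]12N3CC(C(=O)OC)=CC[C@H]3CCC2
F6 | step 21 | bis-silyl ether of 25 (C17 and C21 as tert-butyldimethylsilyl ethers) | C[C@@H](/C=C\[C@@H](O[Si](C)(C)C(C)(C)C)/C=C(/Cl)CCO[Si](C)(C)C(C)(C)C)[C@H]1CCC[C@@]12N3CC(C(=O)OC)=CC[C@H]3CCC2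
F7 | step 21 | C17 tert-butyldimethylsilyl ether of diol ester 26 (C21 hydroxyl free) | C[C@@H](/C=C\[C@@H](O[Si](C)(C)C(C)(C)C)/C=C(/Cl)CCO)[C@H]1CCC[C@@]12N3CC(C(=O)OC)=CC[C@H]3CCC2
F8 | step 21 | C17 tert-butyldimethylsilyl ether of seco acid 27 | C[C@@H](/C=C\[C@@H](O[Si](C)(C)C(C)(C)C)/C=C(/Cl)CCO)[C@H]1CCC[C@@]12N3CC(C(=O)O)=CC[C@H]3CCC2
F9 | step 21 | C17 tert-butyldimethylsilyl ether of target 28 | C[C@H]1/C=C\[C@@H](O[Si](C)(C)C(C)(C)C)/C=C(/Cl)CCOC(=O)C2=CC[C@H]3CCC[C@]4(CCC[C@H]14)N3C2
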